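(The readings were generated by integration on assumed constants; scatter was added.)

The vessel is closed, stirred and isothermal, and the thing to watch in it is the early target reading, which in dusk and in summer rose and then sank.

| flask | starting material | catalyst | remark | time |
|---|---|---|---|---|
| dusk | 0.050 M | 12 mol% | run made earlier |  |
| summer | 0.075 M | 12 mol% | run made earlier |  |
| autumn | 0.10 M | 24 mol% | run made earlier |  |
| flask | 0.10 M | 12 mol% |  | 20 h |

| run | time / h | target / % | starting material / % |
|---|---|---|---|
| dusk | 0.333 | 22.0 | 72.6 |
| dusk | 0.833 | 37.9 | 48.1 |
| dusk | 2.50 | 39.2 | 24.7 |
| dusk | 8.00 | 27.4 | 14.1 |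
| dusk | 20.0 | 24.1 | 12.4 |
| summer | 0.333 | 23.6 | 72.9 |
| summer | 0.833 | 34.6 | 47.1 |
| summer | 2.50 | 33.2 | 22.1 |
| summer | 8.00 | 25.2 | 13.5 |
| summer | 20.0 | 24.8 | 12.6 |
| autumn | 0.333 | 17.6 | 64.0 |
| autumn | 0.833 | 25.0 | 40.6 |
| autumn | 2.50 | 22.6 | 18.2 |
| autumn | 8.00 | 24.8 | 15.7 |
| autumn | 20.0 | 24.7 | 12.6 |

(scatter of a reading: 1 percentage point)

- what was read earlier has a scatter of 1 percentage point, one standard deviation
- steps that have been proposed: isomer of the product A + catalyst <-> isomer of the product B + catalyst; isomer of the product B + catalyst <-> starting material + catalyst; target + catalyst <-> isomer of the product A + catalyst; starting material <-> target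

* time up to 20 h at which target stands highest
* the amount of target, in percent of the starting material charged, at that time

Two chemists dispute this flask. The first reckons in loading: the readings are percentages of the charge, and the flask has the 12 mol% of dusk and summer, so it should repeat them. The mean of their highest target readings, 39.2% and 34.6%, gives 36.9%.

The second, whose side I take, answers that those readings differ by 4.6 percentage points against a scatter of 1 point. The proposed step from target to isomer of the product A has catalyst as a reactant, so its forward rate is pseudo-first-order in target, with a rate constant proportional to c(catalyst). The working quantity is thus c(catalyst) = 0.0120 M, the starting-material charge times the loading.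

The runs then form a ladder: dusk 0.00600 M, summer 0.00900 M, autumn 0.0240 M, with highest target readings 39.2%, 34.6% and 25.0%. The flask stands above summer and below autumn, and my straight interpolation between their readings at 0.833 h gives 32.7%.

The forecast sides with the second chemist: 33% (range 30.5% to 35.5%) at 1.1 h (range 0.8 h to 1.5 h), holding that "Absolute catalyst concentration therefore sets the drain on target". My interpolated figure lies 0.30 points below its number.

The flask gives 33.0% at 1.18 h, inside both forecast ranges and 3.9 points under the loading number.

    isomer of the product A + catalyst ⇌ isomer of the product B + catalyst, rate k1*[catalyst]*[isomer of the product A] forward; the back reaction follows from the equilibrium constant (K = 0.440, k = 5.15 × 10⁻⁴ M⁻¹ s⁻¹)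
    isomer of the product B + catalyst ⇌ starting material + catalyst, rate k2*[catalyst]*[isomer of the product B] forward; the back reaction follows from the equilibrium constant (k = 0.00372 M⁻¹ s⁻¹)
    target + catalyst ⇌ isomer of the product A + catalyst, rate k3*[catalyst]*[target] forward; the back reaction follows from the equilibrium constant (K = 1.70, k = 0.0170 M⁻¹ s⁻¹)
    starting material ⇌ target (K = 1.76, k = 2.63 × 10⁻⁴ s⁻¹)

The forecast's number would fail in a neighbouring flask with 0.40 M of starting material at the same 12 mol%. There the same product gives c(catalyst) = 0.0480 M, twice autumn's, so that neighbour stands beyond the top of the ladder, where autumn's highest target reading was 25.0%. That neighbour gives 24.9%, below the forecast's low end. The loading view keeps the late hours: at 20.0 h that neighbour holds 24.9% target, and the flask holds 24.9%.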